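I could not tell from the oak, alder and birch runs which reactant was being lost, since they moved the enzyme and kept the other charges, so I reckoned the case that is dangerous for a feed: second substrate wasting away, first order in itself, while it waits.

| flask | starting material | second substrate | free enzyme | remark | time |
|---|---|---|---|---|---|
| oak | 0.10 M | 0.105 M | 10 µM | run made earlier |  |
| alder | 0.10 M | 0.105 M | 5 µM | run made earlier |  |
| birch | 0.10 M | 0.105 M | 7.5 µM | run made earlier |  |
| teal | 0.10 M | 0.105 M | 10 µM | everything together at the start | 1.5 h |
| red | 0.10 M (fed, over 80 min) | 0.105 M | 10 µM | all else is in the flask from the start; the feed brings no volume worth counting | 1.5 h |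
| blue | 0.10 M | 0.105 M (fed, over 80 min) | 10 µM | all else is in the flask from the start; the feed brings no volume worth counting | 1.5 h |

| run | time / min | target / % |
|---|---|---|
| oak | 8.00 | 81 |
| oak | 25.0 | 86 |
| oak | 40.0 | 87 |
| oak | 60.0 | 84 |
| oak | 90.0 | 87 |
| alder | 20.0 | 75 |
| alder | 40.0 | 75 |
| alder | 60.0 | 73 |
| alder | 80.0 | 71 |
| alder | 120 | 70 |
| birch | 8.00 | 70 |
| birch | 15.0 | 82 |
| birch | 30.0 | 86 |
| birch | 60.0 | 83 |
| birch | 120 | 82 |

(scatter of a reading: 1.5 percentage points)

1. which flask leads in amount of target, in percent of the starting material charged ("all alike" within 1.5 percentage points) (teal / red / blue / all alike)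
2. how much target is there at the end, in percent of the starting material charged: teal
3. how much target is there at the end, in percent of the starting material charged: red
4. how much target is there at the end, in percent of the starting material charged: blue



If the enzyme's use of second substrate is also first order in it, a constant share of that reagent reaches target. In birch the plateau readings averaged 83.2% of the charge, so I took that share as 79.3%. The reading at 8.00 min then left 16.7% of the starting-material charge unspent as second substrate, which gave a total decay of 0.230 min⁻¹. The lost share of that is the waiting loss, 0.0476 min⁻¹, the fraction of standing second substrate lost each minute.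

Oak, reckoned the same way from a plateau of 86.0%, a share of 81.9% and 6.10% unspent, gave 0.0643 min⁻¹, which is 0.131 higher in powers of ten. One reading's scatter shifts oak's unspent amount by 30.0% of itself, more than the 11.3% it shifts birch's, so I kept birch's figure.

For red, feed and waste together use up the second substrate after 33.8 min, sooner than the 80 min feed ends, by which point 42.3% of the charge has been fed. That was my red. Teal I put at oak's 86.0%, and blue level with it, since a first-order loss takes the same share.

The forecast differed: teal 86%, red 92%, blue 55%, with red leading, on the ground that "a side path first order or higher in starting material would then be suppressed by feeding it".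

The flasks gave teal 87.6%, red 42.4% and blue 68.4%, so teal led, and blue stood 18 percentage points under my figure. Red ended with second substrate at 0% of its charge, although that reagent was charged in excess at 1.05 equivalents, and with 32.8% of the starting material unused. The waiting loss had put red's decomposed reagent at 0.0627 M, and the flask held 0.0550 M.

    starting material + free enzyme ⇌ first complex (K = 450 M⁻¹, k = 20000 M⁻¹ s⁻¹)
    first complex → loaded enzyme + first product (k = 42000 min⁻¹)
    second substrate + loaded enzyme ⇌ second complex (K = 28.0 M⁻¹, k = 1.00 × 10⁵ M⁻¹ min⁻¹)
    second complex → free enzyme + target (k = 2700 min⁻¹)
    starting material ⇌ dormant form (K = 1.40, k = 0.00920 min⁻¹)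
    second substrate → decomposed reagent (k = 0.0330 min⁻¹)
    starting material + target → side product (k = 0.140 M⁻¹ min⁻¹)

For the neighbour of teal with 0.063 M of second substrate, the waiting loss over birch's decay scaled to teal's enzyme gives 53.2% target. The computed flask held 41.9%, with side product at 28.8%.

All runs were generated by integration on assumed constants; scatter was added.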